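Assumption: tributyl(benzyloxymethyl)stannane and the chiral silver–NHC complex of step 2 are taken as purchasable reagents. Ring positions are numbered C1–C10 as defined in the first section, also in the monocyclic intermediates, and stereodescriptors of bicyclic compounds refer to this numbering.

## The problem

Target 27 is a trans-fused hydroazulene. Ring B is a cycloheptene (C1–C7): C1 carries the angelate, C2=C3 carries the C3 methyl, C5 carries the 4-hydroxybenzoate. It is fused along C6–C7 to cyclopentane ring A (C6–C10), in which C7 is a quaternary methyl-bearing carbon and C10 a tertiary carbinol with an isopropyl group. Five stereocentres are needed: the fully substituted C7 and C10, the ring-fusion CH at C6 (trans to the C7 methyl), and the two acyloxy carbons C1 and C5, which are cis to each other and to H-6. C7 is the natural anchor. Once it is set by a catalyst, C6 can be set against it, C10 against C6, and C6 can then direct the C5 carbinol, while the neopentyl C1 is best set last by reducing a ketone. The fragile groups are the angelate (Z to E isomerisation to the tiglate), the allylic C1 ester, the tertiary C10 alcohol (dehydration, and retro-aldol once C5 is a carbonyl) and the phenol, which must be unmasked beside two esters. The trisubstituted alkene must also end on the C1 side of C3 and not on the C5 side. The enabling feature is the hidden symmetry of ring B: C1 and C5 are both secondary carbinols, attached to the neighbouring ring A carbons C7 and C6 and bridged by C2–C3–C4 with the extra carbon on C3. Ring B is therefore the (4+3) union of a C1/C7/C6/C5 dialdehyde with a 2-substituted allyl unit that is nucleophilic at both CH2 ends.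

## Retrosynthesis

**27 ⇒ 26 ⇒ 23 + 24.** The last skeletal event is cleavage of the two O–Si bonds of 26, and before it formation of the C1–O acyl bond from alcohol 23 and angelic acid 24. The (Z)-2-methylbut-2-enoyl group would not survive hydride, base or oxidant, so it must come after every redox step. Precursor 23 lacks the most labile ester. The forward reaction must acylate a hindered neopentyl allylic alcohol without Z/E scrambling.

**23 ⇒ 22 ⇒ 20 (through 21).** The C1 carbinol hydrogen is removed to give enone 22, and the C2=C3 double bond is traced back to the exocyclic methylene of 20. In 20 the methylene sits between two nearly equivalent CH2 groups, so direct isomerisation would not distinguish C2 from C4. A C1 carbonyl makes the C1 side unique, because conjugation pulls the alkene to C2=C3. The price is that C1 must be re-made by a face-selective 1,2-reduction. The gain is that either C1 epimer of 20 is usable.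

**20 ⇒ 16 + 19, and 19 ⇒ 17.** The C5–O acyl bond is cut to diol 16 and silyl-protected acid 19, made from 4-hydroxybenzoic acid 17. Acylating C5 first is preferred to the reverse order because C5–OH is flanked by a CH, whereas C1–OH is neopentyl. The forward reaction has to exploit this steric difference.

**16 ⇒ 10 + 14 (key).** Both C4–C5 and C1–C2 are cut. This removes ring B, two carbinol stereocentres and four carbons at once and leaves monocyclic dialdehyde 10 and the achiral iodide/allylsilane 14. Cuts through C6–C7 or C7–C1 would give up the ring-fusion stereochemistry, and cuts at C2–C3/C3–C4 would not use the symmetry. The forward reaction must add to the C5 aldehyde from the correct face and close a seven-membered ring in preference to intermolecular reaction.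

**14 ⇒ 13 ⇒ 11.** The C–I bond comes from a C–Cl bond and the C–Si bond from the second C–Cl bond of the symmetric dichloride 11. Only mono-substitution is required.

**10 ⇒ 9 ⇒ 8 ⇒ 7 ⇒ 6.** Both aldehydes come from primary alcohols (9), and these from benzyl ethers (8) that are removed by hydrogenolysis, orthogonal to the tertiary silyl ether. The C10–isopropyl bond is cut back to ketone 6. In 6 the C10 carbonyl is the only electrophile, so the isopropyl nucleophile needs no chemoselectivity, only attack anti to the C6 arm.

**6 ⇒ 5 ⇒ 3.** The C6–C5 bond (enol silane alkylation) and the C7–methyl bond (conjugate addition) are cut. Conjugate addition is preferred to base enolisation of a preformed ketone because it sets C7 under catalyst control and delivers the enolate on the hindered C6 side. The forward alkylation must place C5 trans to the C7 oxymethyl arm.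

**3 ⇒ 1.** The C7–C1 bond is cut to the vinylogous ester 1 and an alkoxymethyl anion equivalent. This is a carbonyl addition with transposition and involves no stereochemistry.

## Roads not taken

**Alternative 1:** The cut is C6–C7 inside ring A. An acyclic α-diazo-β-keto ester A2 with a purchased methyl-bearing stereocentre would be decomposed by a dirhodium carboxylate catalyst. The carbenoid at C6 inserts into the tertiary C7–H bond with retention and gives cyclopentanone A1.
- Merits: the absolute configuration at C7 is bought and not dependent on a catalyst's enantioselectivity; 1,5-insertion into a tertiary C–H bond is a favourable case; C5 arrives at the ester level.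
- Weak points: it solves only ring A, so an annulation such as step 10 is still needed. The β-keto ester of A1 would enolise with an isopropyl organometallic, so C5 must be reduced and protected before C10 can be built. A2 itself needs several steps, and the C–H bonds next to the silyloxy group are a competing insertion site.
- Comparison: Alternative 1 is stronger on absolute stereocontrol at C7. The chosen plan sets against this a three-step entry to ketone 6 in which C5 is already at the oxidation level that is carried forward.

**Alternative 2:** The cuts are C7–C1 and C6–C5. Irradiation of 3-methylcyclopent-2-en-1-one A3 with the bis-silyloxy cyclopentene A4 would give the cyclobutane photoadduct A5. Glycol cleavage of its C1–C5 bond would open it to the hydroazulene trione A6.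
- Merits: the bicyclic skeleton with the C7 and C3 methyls and oxygen at C1, C5 and C10 is reached in two or three operations from trivial materials. This is far shorter than the ten steps the chosen plan needs to reach 16.
- Weak points: the photocycloaddition is racemic. A6 carries three ketones, two of them flanking C6 as a β-diketone, so the ring-fusion centre is lost and must be re-established trans. The isopropyl group must then be added to one ketone of three, the C2=C3 alkene introduced by a regioselective desaturation, and C1 and C5 reduced with control.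
- Comparison: the chosen plan is longer to the skeleton. In return it has enantiocontrol, and each oxygen is differentiated when it is made (C10 is built while it is the only carbonyl).

**Alternative 3:** The cuts are C1–C2 and C3–C4, with cleavage of a cyclopropane bond C6–C1. A rhodium carbonyl chloride catalyst would couple the ring-fused vinylcyclopropane A7 with propyne A8 to the cycloheptadiene A9.
- Merits: the C2=C3 alkene with its methyl and the C1 oxygen with its configuration are delivered directly, and C5 and C10 emerge as differentiated enol derivatives. This is better than the chosen plan, which needs the redox detour of steps 13 and 14.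
- Weak points: A7 is a bicyclo[3.1.0]hexene with three contiguous stereocentres, two of them quaternary, and is harder to make than dialdehyde 10. The orientation of propyne (methyl on C3 or C2) and the choice of cyclopropane bond are not assured. C6 becomes sp2, so the trans ring fusion and the C10 carbinol would both have to be set late on a polyfunctional intermediate.
- Comparison: the chosen plan sets against Alternative 3 a simple annulation precursor in which C6, C7 and C10 are fixed before ring B is closed.

Key step: step 10

## Route

Step 1
Reactants: 1 3-ethoxycyclopent-2-en-1-one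
Product: 3 3-(benzyloxymethyl)cyclopent-2-en-1-one, via lithium alkoxide adduct 2 (not isolated)
Conditions: Bu3SnCH2OBn, n-BuLi, THF, −78 °C; then 1, −78 °C; then 1 M HCl, 0 °C → rt
Reagents that add atoms: tributyl(benzyloxymethyl)stannane (as its lithium derivative), CCCC[Sn](CCCC)(CCCC)COCc1ccccc1; water (supplies the carbonyl oxygen on hydrolysis), O
Why: Stork–Danheiser sequence: the α-alkoxy organolithium from tin–lithium exchange adds 1,2 to the vinylogous ester, and acid hydrolysis of the enol ether with loss of the tertiary hydroxyl transposes the carbonyl to give the 3-substituted enone; no stereocentre is formed.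

Step 2
Reactants: 3 3-(benzyloxymethyl)cyclopent-2-en-1-one
Product: 5 (S)-{[3-(benzyloxymethyl)-3-methylcyclopent-1-en-1-yl]oxy}triethylsilane, via aluminium enolate 4 (not isolated)
Conditions: Me3Al, Cu(OTf)2 (5 mol%), chiral silver–NHC complex Ag2L2 (2.5 mol%; L = 4,5-diphenyl-1-(2-sulfonatophenyl)-3-(2,4,6-trimethylphenyl)imidazolin-2-ylidene, enantiomer chosen for (S)-5), THF, −78 °C; then Et3SiOTf, −78 → 0 °C
Reagents that add atoms: trimethylaluminium, C[Al](C)C; triethylsilyl triflate, CC[Si](CC)(CC)OS(=O)(=O)C(F)(F)F
Why: Copper–NHC-catalysed asymmetric conjugate addition of a trialkylaluminium to a β-substituted cyclopentenone builds the all-carbon quaternary C7, its configuration being set by the ligand; silylation of the aluminium enolate fixes the enolate on the hindered C6 side for step 3.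

Step 3
Reactants: 5 (S)-{[3-(benzyloxymethyl)-3-methylcyclopent-1-en-1-yl]oxy}triethylsilane
Product: 6 (2S,3S)-2,3-bis(benzyloxymethyl)-3-methylcyclopentan-1-one
Conditions: BnOCH2Cl, TiCl4, CH2Cl2, −78 °C
Reagents that add atoms: benzyl chloromethyl ether, ClCOCc1ccccc1
Why: Mukaiyama-type alkylation: TiCl4 ionises the chloromethyl ether to an oxocarbenium ion that the enol silane attacks at carbon (C6–C5 bond). Attack should occur anti to the C7 benzyloxymethyl arm, which is the larger group once its oxygen is complexed by TiCl4, so that C5 ends trans to C1 and cis to the C7 methyl.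

Step 4
Reactants: 6 (2S,3S)-2,3-bis(benzyloxymethyl)-3-methylcyclopentan-1-one
Product: 7 (1R,2S,3S)-2,3-bis(benzyloxymethyl)-3-methyl-1-(propan-2-yl)cyclopentan-1-ol
Conditions: i-PrMgCl, CeCl3 (anhydrous), THF, −78 → 0 °C
Reagents that add atoms: isopropylmagnesium chloride, CC(C)[Mg]Cl
Why: Cerium-mediated Grignard 1,2-addition suppresses enolisation and β-hydride reduction of the hindered ketone. The isopropyl group enters anti to the adjacent C6 arm (chelation of the metal between the carbonyl and the C5 ether oxygen acts in the same sense), which puts the C10 oxygen cis to C5.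

Step 5
Reactants: 7 (1R,2S,3S)-2,3-bis(benzyloxymethyl)-3-methyl-1-(propan-2-yl)cyclopentan-1-ol
Product: 8 {[(1R,2S,3S)-2,3-bis(benzyloxymethyl)-3-methyl-1-(propan-2-yl)cyclopentyl]oxy}trimethylsilane
Conditions: Me3SiOTf, 2,6-lutidine, CH2Cl2, −78 → 0 °C
Reagents that add atoms: trimethylsilyl triflate, C[Si](C)(C)OS(=O)(=O)C(F)(F)F
Why: Silyl triflate with a hindered base is the standard silylation of hindered tertiary alcohols; the ether blocks retro-aldol and dehydration once C5 becomes an aldehyde.

Step 6
Reactants: 8 {[(1R,2S,3S)-2,3-bis(benzyloxymethyl)-3-methyl-1-(propan-2-yl)cyclopentyl]oxy}trimethylsilane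
Product: 9 [(1S,2S,3R)-1-methyl-3-(propan-2-yl)-3-(trimethylsilyloxy)cyclopentane-1,2-diyl]dimethanol
Conditions: H2 (1 atm), 10% Pd/C, EtOAc, rt
Reagents that add atoms: none
Why: Hydrogenolysis cleaves both benzyl ethers under neutral aprotic conditions; the substrate has no alkene and the tertiary silyl ether is not affected.

Step 7
Reactants: 9 [(1S,2S,3R)-1-methyl-3-(propan-2-yl)-3-(trimethylsilyloxy)cyclopentane-1,2-diyl]dimethanol
Product: 10 (1S,2R,3R)-1-methyl-3-(propan-2-yl)-3-(trimethylsilyloxy)cyclopentane-1,2-dicarbaldehyde
Conditions: (COCl)2, DMSO, CH2Cl2, −78 °C; then Et3N, −78 → −20 °C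
Reagents that add atoms: none
Why: Swern oxidation takes both primary alcohols to aldehydes without over-oxidation; the trans 1,4-diol cannot lactolise, and the low temperature limits epimerisation at C6, the only enolisable position.

Step 8
Reactants: 11 3-chloro-2-(chloromethyl)prop-1-ene
Product: 13 [2-(chloromethyl)prop-2-en-1-yl]trimethylsilane, via allyltrichlorosilane 12 (not isolated)
Conditions: HSiCl3, Et3N, CuCl (cat.), Et2O, rt (excess 11); then MeMgBr, Et2O, 0 °C → reflux
Reagents that add atoms: trichlorosilane, Cl[SiH](Cl)Cl; methylmagnesium bromide, C[Mg]Br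
Why: Copper-catalysed silylation of an allylic chloride with HSiCl3/Et3N, run with excess dichloride for mono-substitution, followed by exhaustive methylation of the Si–Cl bonds by the Grignard reagent.

Step 9
Reactants: 13 [2-(chloromethyl)prop-2-en-1-yl]trimethylsilane
Product: 14 [2-(iodomethyl)prop-2-en-1-yl]trimethylsilane
Conditions: NaI, acetone, rt, dark
Reagents that add atoms: sodium iodide, [Na+].[I-]
Why: Finkelstein exchange at a primary allylic chloride, driven by precipitation of NaCl; the allylsilane is untouched.

Step 10
Reactants: 10 (1S,2R,3R)-1-methyl-3-(propan-2-yl)-3-(trimethylsilyloxy)cyclopentane-1,2-dicarbaldehyde; 14 [2-(iodomethyl)prop-2-en-1-yl]trimethylsilane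
Product: 16 (1R,5S,6S,7S,10R)-7-methyl-3-methylidene-10-(propan-2-yl)-10-(trimethylsilyloxy)-trans-hydroazulene-1,5-diol, via mono-adduct hydroxy aldehyde 15 (not isolated)
Conditions: SnF2, THF, 0 °C → rt, slow addition of 14 (1.05 equiv); then CH2Cl2, −78 °C, BF3·OEt2; aq NaHCO3
Reagents that add atoms: none
Why: SnF2 inserts into the C–I bond of 14 to give an allyltin trihalide (tin becomes tetravalent) that adds to an aldehyde of 10 through a six-membered cyclic transition state with allylic transposition (Barbier-type allylation), forming C4–C5 and the tin alkoxide of 15; BF3·OEt2 then activates the remaining aldehyde and the pendant allylsilane attacks through its CH2 terminus (Hosomi–Sakurai reaction), forming C1–C2, expelling Me3SiF and leaving the exocyclic methylene on C3. The closest known reaction type is the stepwise (3+4) annulation of 1,4-dicarbonyl compounds with this same iodide/allylsilane to give methylenecycloheptanediols. Ring B closes in the second stage by 7-exo-trig attack on the C1 carbonyl, with both carbons of the allylsilane double bond becoming ring members; the trans formyl groups on ring A cannot form a five-membered lactol and preset the trans ring fusion. C5 is controlled by C6: the formyl hydrogen, not the oxygen, should lie under ring A between the C7 methyl and the C10 silyloxy group (both cis to this formyl group), and the allyl carbon should approach from the C7 flank, anti to the more heavily substituted C10, which gives O-5 cis to H-6. C1 is controlled in the ring closure: the tin alkoxide on O-5 can bridge to the C1 carbonyl oxygen and hold the C1=O bond syn to C7–C6, which places O-1 on the face of O-5 and anti to the C7 methyl. The step needs only the C5 configuration, because C1 is re-made in steps 13 and 14 and both C1 epimers converge on 22. It needs no chemoselectivity between the two aldehydes, because the reagent is symmetric and either order of addition gives the same constitution; slow addition of one equivalent of 14 at moderate dilution should suppress double intermolecular allylation.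

Step 11
Reactants: 17 4-hydroxybenzoic acid
Product: 19 4-(tert-butyldimethylsilyloxy)benzoic acid, via bis-silylated ester 18 (not isolated)
Conditions: t-BuMe2SiCl (2.3 equiv), imidazole, DMF, rt; then AcOH–H2O–THF, rt
Reagents that add atoms: tert-butyldimethylsilyl chloride, CC(C)(C)[Si](C)(C)Cl
Why: Both hydroxyls are silylated and the far more labile silyl ester is then hydrolysed selectively, leaving the aryl silyl ether.

Step 12
Reactants: 16 (1R,5S,6S,7S,10R)-7-methyl-3-methylidene-10-(propan-2-yl)-10-(trimethylsilyloxy)-trans-hydroazulene-1,5-diol; 19 4-(tert-butyldimethylsilyloxy)benzoic acid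
Product: 20 (1R,5S,6S,7S,10R)-1-hydroxy-7-methyl-3-methylidene-10-(propan-2-yl)-10-(trimethylsilyloxy)-trans-hydroazulen-5-yl 4-(tert-butyldimethylsilyloxy)benzoate
Conditions: 19 (1.1 equiv), EDC·HCl, DMAP, CH2Cl2, 0 °C → rt
Reagents that add atoms: none
Why: Steglich esterification; the C5 hydroxyl is equatorial and flanked by a CH, whereas the C1 hydroxyl is neopentyl (next to quaternary C7) and should acylate much more slowly, so a slight excess of acid should give the C5 mono-ester.

Step 13
Reactants: 20 (1R,5S,6S,7S,10R)-1-hydroxy-7-methyl-3-methylidene-10-(propan-2-yl)-10-(trimethylsilyloxy)-trans-hydroazulen-5-yl 4-(tert-butyldimethylsilyloxy)benzoate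
Product: 22 (5S,6S,7S,10R)-3,7-dimethyl-1-oxo-10-(propan-2-yl)-10-(trimethylsilyloxy)-trans-hydroazul-2-en-5-yl 4-(tert-butyldimethylsilyloxy)benzoate, via β,γ-unsaturated ketone 21 (not isolated)
Conditions: Dess–Martin periodinane, CH2Cl2, 0 °C → rt; Na2S2O3/NaHCO3 work-up; then DBU (0.2 equiv), CH2Cl2, 0 °C
Reagents that add atoms: none
Why: Dess–Martin oxidation of the hindered C1 alcohol, then base-catalysed β,γ to α,β isomerisation through the dienolate moves the exocyclic alkene into conjugation. This fixes the double bond at C2=C3, since only the C1 side carries a carbonyl; catalytic base at low temperature should avoid vinylogous elimination of the C5 ester.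

Step 14
Reactants: 22 (5S,6S,7S,10R)-3,7-dimethyl-1-oxo-10-(propan-2-yl)-10-(trimethylsilyloxy)-trans-hydroazul-2-en-5-yl 4-(tert-butyldimethylsilyloxy)benzoate
Product: 23 (1R,5S,6S,7S,10R)-1-hydroxy-3,7-dimethyl-10-(propan-2-yl)-10-(trimethylsilyloxy)-trans-hydroazul-2-en-5-yl 4-(tert-butyldimethylsilyloxy)benzoate
Conditions: LiBH(s-Bu)3 (L-Selectride), THF, −78 °C; AcOH quench at −78 °C
Reagents that add atoms: none
Why: 1,2-Reduction by a bulky trialkylborohydride (the β,β-disubstituted enone disfavours conjugate reduction, and the esters survive at −78 °C). Hydride should enter from the outer face of ring B, anti to the C7–C6 ring bond (equatorial attack), giving the pseudo-axial C1 alcohol trans to the C7 methyl and cis to the C5 ester.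

Step 15
Reactants: 23 (1R,5S,6S,7S,10R)-1-hydroxy-3,7-dimethyl-10-(propan-2-yl)-10-(trimethylsilyloxy)-trans-hydroazul-2-en-5-yl 4-(tert-butyldimethylsilyloxy)benzoate; 24 angelic acid ((Z)-2-methylbut-2-enoic acid)
Product: 26 (1R,5S,6S,7S,10R)-3,7-dimethyl-1-{[(Z)-2-methylbut-2-enoyl]oxy}-10-(propan-2-yl)-10-(trimethylsilyloxy)-trans-hydroazul-2-en-5-yl 4-(tert-butyldimethylsilyloxy)benzoate, via mixed anhydride 25 (not isolated)
Conditions: 24, 2,4,6-trichlorobenzoyl chloride, Et3N, toluene, rt; then 23, toluene, 75 °C
Reagents that add atoms: none
Why: Yamaguchi-type esterification through the mixed anhydride 25; under these DMAP-free conditions hindered secondary alcohols are angeloylated with little Z to E isomerisation, and C1 is not touched, so its configuration is retained.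

Step 16
Reactants: 26 (1R,5S,6S,7S,10R)-3,7-dimethyl-1-{[(Z)-2-methylbut-2-enoyl]oxy}-10-(propan-2-yl)-10-(trimethylsilyloxy)-trans-hydroazul-2-en-5-yl 4-(tert-butyldimethylsilyloxy)benzoate
Product: 27 (1R,5S,6S,7S,10R)-10-hydroxy-3,7-dimethyl-1-{[(Z)-2-methylbut-2-enoyl]oxy}-10-(propan-2-yl)-trans-hydroazul-2-en-5-yl 4-hydroxybenzoate (target)
Conditions: HF·pyridine, pyridine, THF, 0 °C → rt
Reagents that add atoms: none
Why: Fluoride cleaves the aryl silyl ether and the tertiary trimethylsilyl ether; buffered HF·pyridine is mild enough for the angelate, the benzoate and the allylic C1–O bond.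

## Compound list

1 | 3-ethoxycyclopent-2-en-1-one | CCOC1=CC(=O)CC1 | starting material
2 | lithium 1-(benzyloxymethyl)-3-ethoxycyclopent-2-en-1-olate (racemic) | CCOC1=CC([O-])(COCc2ccccc2)CC1.[Li+] | intermediate
3 | 3-(benzyloxymethyl)cyclopent-2-en-1-one | O=C1CCC(COCc2ccccc2)=C1 | intermediate
4 | dimethylaluminium (S)-3-(benzyloxymethyl)-3-methylcyclopent-1-en-1-olate | c1ccccc1COC[C@@]1(C)CCC(O[Al](C)C)=C1 | intermediate
5 | (S)-{[3-(benzyloxymethyl)-3-methylcyclopent-1-en-1-yl]oxy}triethylsilane | c1ccccc1COC[C@@]1(C)CCC(O[Si](CC)(CC)CC)=C1 | intermediate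
6 | (2S,3S)-2,3-bis(benzyloxymethyl)-3-methylcyclopentan-1-one | c1ccccc1COC[C@@]1(C)CCC(=O)[C@@H]1COCc1ccccc1 | intermediate
7 | (1R,2S,3S)-2,3-bis(benzyloxymethyl)-3-methyl-1-(propan-2-yl)cyclopentan-1-ol | c1ccccc1COC[C@@]1(C)CC[C@@](O)(C(C)C)[C@@H]1COCc1ccccc1 | intermediate
8 | {[(1R,2S,3S)-2,3-bis(benzyloxymethyl)-3-methyl-1-(propan-2-yl)cyclopentyl]oxy}trimethylsilane | c1ccccc1COC[C@@]1(C)CC[C@@](O[Si](C)(C)C)(C(C)C)[C@@H]1COCc1ccccc1 | intermediate
9 | [(1S,2S,3R)-1-methyl-3-(propan-2-yl)-3-(trimethylsilyloxy)cyclopentane-1,2-diyl]dimethanol | OC[C@@]1(C)CC[C@@](O[Si](C)(C)C)(C(C)C)[C@@H]1CO | intermediate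
10 | (1S,2R,3R)-1-methyl-3-(propan-2-yl)-3-(trimethylsilyloxy)cyclopentane-1,2-dicarbaldehyde (trans ring A dialdehyde) | O=C[C@@]1(C)CC[C@@](O[Si](C)(C)C)(C(C)C)[C@@H]1C=O | intermediate
11 | 3-chloro-2-(chloromethyl)prop-1-ene | C=C(CCl)CCl | starting material
12 | trichloro[2-(chloromethyl)prop-2-en-1-yl]silane | C=C(CCl)C[Si](Cl)(Cl)Cl | intermediate
13 | [2-(chloromethyl)prop-2-en-1-yl]trimethylsilane | C=C(CCl)C[Si](C)(C)C | intermediate
14 | [2-(iodomethyl)prop-2-en-1-yl]trimethylsilane (3-iodo-2-(trimethylsilylmethyl)prop-1-ene) | C=C(CI)C[Si](C)(C)C | intermediate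
15 | (1S,2S,3R)-2-[(1S)-1-hydroxy-3-(trimethylsilylmethyl)but-3-en-1-yl]-1-methyl-3-(propan-2-yl)-3-(trimethylsilyloxy)cyclopentane-1-carbaldehyde (formed as its tin alkoxide) | O=C[C@@]1(C)CC[C@@](O[Si](C)(C)C)(C(C)C)[C@@H]1[C@@H](O)CC(=C)C[Si](C)(C)C | intermediate
16 | (1R,5S,6S,7S,10R)-7-methyl-3-methylidene-10-(propan-2-yl)-10-(trimethylsilyloxy)-trans-hydroazulene-1,5-diol | O[C@@H]1CC(=C)C[C@H](O)[C@@H]2[C@]1(C)CC[C@@]2(O[Si](C)(C)C)C(C)C | intermediate
17 | 4-hydroxybenzoic acid | OC(=O)c1ccc(O)cc1 | starting material
18 | tert-butyldimethylsilyl 4-(tert-butyldimethylsilyloxy)benzoate | CC(C)(C)[Si](C)(C)OC(=O)c1ccc(O[Si](C)(C)C(C)(C)C)cc1 | intermediate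
19 | 4-(tert-butyldimethylsilyloxy)benzoic acid | OC(=O)c1ccc(O[Si](C)(C)C(C)(C)C)cc1 | intermediate
20 | C5 ester of 16 with 19, free C1–OH, (1R,5S,6S,7S,10R) | O[C@@H]1CC(=C)C[C@H](OC(=O)c3ccc(O[Si](C)(C)C(C)(C)C)cc3)[C@@H]2[C@]1(C)CC[C@@]2(O[Si](C)(C)C)C(C)C | intermediate
21 | C1 ketone with exocyclic C3 methylene, (5S,6S,7S,10R) | O=C1CC(=C)C[C@H](OC(=O)c3ccc(O[Si](C)(C)C(C)(C)C)cc3)[C@@H]2[C@]1(C)CC[C@@]2(O[Si](C)(C)C)C(C)C | intermediate
22 | conjugated C1 ketone, C2=C3, (5S,6S,7S,10R) | O=C1C=C(C)C[C@H](OC(=O)c3ccc(O[Si](C)(C)C(C)(C)C)cc3)[C@@H]2[C@]1(C)CC[C@@]2(O[Si](C)(C)C)C(C)C | intermediate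
23 | allylic C1 alcohol, (1R,5S,6S,7S,10R) | O[C@@H]1C=C(C)C[C@H](OC(=O)c3ccc(O[Si](C)(C)C(C)(C)C)cc3)[C@@H]2[C@]1(C)CC[C@@]2(O[Si](C)(C)C)C(C)C | intermediate
24 | angelic acid, (Z)-2-methylbut-2-enoic acid | C/C=C(/C)C(=O)O | starting material
25 | (Z)-2-methylbut-2-enoic 2,4,6-trichlorobenzoic anhydride | C/C=C(/C)C(=O)OC(=O)c1c(Cl)cc(Cl)cc1Cl | intermediate
26 | bis-silyl protected target: C1 angelate, C5 4-(tert-butyldimethylsilyloxy)benzoate, C10 trimethylsilyl ether, (1R,5S,6S,7S,10R) | C/C=C(/C)C(=O)O[C@@H]1C=C(C)C[C@H](OC(=O)c3ccc(O[Si](C)(C)C(C)(C)C)cc3)[C@@H]2[C@]1(C)CC[C@@]2(O[Si](C)(C)C)C(C)C | intermediate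
27 | (1R,5S,6S,7S,10R)-10-hydroxy-3,7-dimethyl-1-{[(Z)-2-methylbut-2-enoyl]oxy}-10-(propan-2-yl)-trans-hydroazul-2-en-5-yl 4-hydroxybenzoate (CNP0273650.2) | C/C=C(/C)C(=O)O[C@@H]1C=C(C)C[C@H](OC(=O)c2ccc(O)cc2)[C@@H]2[C@]1(C)CC[C@@]2(O)C(C)C | target

## Step count and least certain steps

Total: 16 steps. Longest linear sequence: 13 steps (steps 1–7, 10, 12–16, from 3-ethoxycyclopent-2-en-1-one); steps 8–9 and 11 are side branches.

**Step 10 (key).** The most likely failure is poor facial selectivity at C5. The C5 formyl group is flanked by two fully substituted carbons, so the steric bias between the C7 and C10 flanks may be small. Double intermolecular allylation is the second concern. Fallback: if 10 and 14 give mainly the C5-epimeric diol F1, this is esterified with 19 under Mitsunobu conditions (PPh3, diisopropyl azodicarboxylate, THF). That inverts C5 and installs the aroyl group in one operation, and it rejoins the route at 20. The neopentyl C1 hydroxyl cannot be displaced, and its configuration is irrelevant because it is oxidised in step 13.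

**Step 3.** Facial selectivity at C6 may be low, because methyl and benzyloxymethyl on C7 differ little in size unless the ether is complexed by the Lewis acid. Fallback: from 5, a Mukaiyama aldol with aqueous formaldehyde and Yb(OTf)3 gives the β-hydroxy ketone F2, (2S,3S)-3-(benzyloxymethyl)-2-(hydroxymethyl)-3-methylcyclopentan-1-one. The aldol is reversible and C6 can equilibrate trans to the larger arm, and the diastereomers are easier to separate at this stage. Acid-catalysed benzylation with benzyl 2,2,2-trichloroacetimidate returns to 6.

**Step 12.** Chemoselectivity may be lost: the C10 substituents crowd the C5 hydroxyl, so acylation at C1 or bis-acylation could compete. Fallback: from 10 and 14, stop the annulation after the SnF2 stage and isolate 15, which has a single hydroxyl. Esterify it with 19 (EDC·HCl, DMAP) to the acylated hydroxy aldehyde F3, then close ring B with BF3·OEt2. This gives 20 directly, with the two oxygens differentiated by construction.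

**Step 14.** Hydride may instead be delivered anti to the angular methyl (axial attack), giving the C1 epimer, or conjugate reduction may compete at this hindered carbonyl. Fallback: switch from substrate to reagent control. Corey–Bakshi–Shibata reduction of 22 with catecholborane and the 2-methyl-CBS-oxazaborolidine enantiomer matched to the required face returns to 23. This fallback makes no new compound (F0).

**Step 15.** The angelate may isomerise to the tiglate, or the neopentyl allylic alcohol may not acylate. Fallback: from 23, carbodiimide coupling with 2-[bis(2,2,2-trifluoroethoxy)phosphoryl]propanoic acid gives the phosphonate ester F4 (α-phosphono acids acylate hindered alcohols readily). Still–Gennari olefination with acetaldehyde (KN(SiMe3)2, 18-crown-6, THF, −78 °C) then builds the (Z)-2-methylbut-2-enoate on the molecule and rejoins the route at 26.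

## Further compounds

F1 | step 10 | (1R,5R,6S,7S,10R)-7-methyl-3-methylidene-10-(propan-2-yl)-10-(trimethylsilyloxy)-trans-hydroazulene-1,5-diol (C5 epimer of 16) | O[C@@H]1CC(=C)C[C@@H](O)[C@@H]2[C@]1(C)CC[C@@]2(O[Si](C)(C)C)C(C)C
F2 | step 3 | (2S,3S)-3-(benzyloxymethyl)-2-(hydroxymethyl)-3-methylcyclopentan-1-one | c1ccccc1COC[C@@]1(C)CCC(=O)[C@@H]1CO
F3 | step 12 | (1S)-1-[(1S,2S,5R)-2-formyl-2-methyl-5-(propan-2-yl)-5-(trimethylsilyloxy)cyclopentyl]-3-(trimethylsilylmethyl)but-3-en-1-yl 4-(tert-butyldimethylsilyloxy)benzoate | O=C[C@@]1(C)CC[C@@](O[Si](C)(C)C)(C(C)C)[C@@H]1[C@@H](OC(=O)c2ccc(O[Si](C)(C)C(C)(C)C)cc2)CC(=C)C[Si](C)(C)C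
F0 | step 14 | none | none
F4 | step 15 | C1 2-[bis(2,2,2-trifluoroethoxy)phosphoryl]propanoate of 23 (phosphonate α-carbon unassigned) | CC(C(=O)O[C@@H]1C=C(C)C[C@H](OC(=O)c3ccc(O[Si](C)(C)C(C)(C)C)cc3)[C@@H]2[C@]1(C)CC[C@@]2(O[Si](C)(C)C)C(C)C)P(=O)(OCC(F)(F)F)OCC(F)(F)F
A1 | alternative 1 | methyl (1R,2S)-2-(tert-butyldimethylsilyloxymethyl)-2-methyl-5-oxocyclopentane-1-carboxylate | COC(=O)[C@H]1C(=O)CC[C@]1(C)CO[Si](C)(C)C(C)(C)C
A2 | alternative 1 | methyl (6S)-7-(tert-butyldimethylsilyloxy)-2-diazo-6-methyl-3-oxoheptanoate | COC(=O)C(=[N+]=[N-])C(=O)CC[C@H](C)CO[Si](C)(C)C(C)(C)C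
A3 | alternative 2 | 3-methylcyclopent-2-en-1-one | CC1=CC(=O)CC1
A4 | alternative 2 | 4-methyl-1,2-bis(trimethylsilyloxy)cyclopent-1-ene | CC1CC(O[Si](C)(C)C)=C(O[Si](C)(C)C)C1
A5 | alternative 2 | cis-anti-cis tricyclic photoadduct, bis(trimethylsilyl) ether of the cyclobutane-1,2-diol | O=C1CC[C@@]2(C)[C@@H]1[C@]1(O[Si](C)(C)C)C[C@@H](C)C[C@]21O[Si](C)(C)C
A6 | alternative 2 | 3,7-dimethylhydroazulene-1,5,10-trione (cis-fused as formed) | O=C1CC[C@@]2(C)[C@@H]1C(=O)C[C@@H](C)CC2=O
A7 | alternative 3 | ring-fused vinylcyclopropane: 2-acetoxy-1-[1-(tert-butyldimethylsilyloxy)vinyl]-6-(4-methoxybenzyloxy)-5-methylbicyclo[3.1.0]hex-2-ene | C=C(O[Si](C)(C)C(C)(C)C)[C@]12[C@@H](OCc3ccc(OC)cc3)[C@@]1(C)CC=C2OC(C)=O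
A8 | alternative 3 | propyne | CC#C
A9 | alternative 3 | bicyclic cycloheptadiene with C1 4-methoxybenzyl ether, C5 silyl enol ether and C10 enol acetate | CC1=C[C@@H](OCc2ccc(OC)cc2)[C@@]2(C)CC=C(OC(C)=O)C2=C(O[Si](C)(C)C(C)(C)C)C1
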